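Late in the north run the readings stood level near 287.9 mM from 2.0 min on, with 462 mM of the substrate charge not found in product. Partner, the limiting reagent in that flask, ended 87.1 mM short of its charge in product, and I took this shortfall as partner lost along a path that makes no product.

| setting | east | south-east | north | south |
|---|---|---|---|---|
| substrate | 250 mM | 250 mM | 750 mM | 750 mM |
| partner | 375 mM | 560 mM | 375 mM | 750 mM |
| time |  |  |  | 8.0 min |

| run | time / min | [product] / mM |
|---|---|---|
| east run | 1.0 | 64.4 |
| east run | 2.0 | 131.2 |
| east run | 3.0 | 161.2 |
| east run | 4.0 | 177.0 |
| east run | 5.0 | 184.0 |
| east run | 6.0 | 189.7 |
| east run | 7.0 | 192.3 |
| east run | 8.0 | 194.2 |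
| south-east run | 1.0 | 96.9 |
| south-east run | 2.0 | 170.6 |
| south-east run | 3.0 | 197.3 |
| south-east run | 4.0 | 210.2 |
| south-east run | 5.0 | 218.5 |
| south-east run | 6.0 | 223.1 |
| south-east run | 7.0 | 226.0 |
| south-east run | 8.0 | 227.2 |
| north run | 1.0 | 264.6 |
| north run | 2.0 | 287.8 |
| north run | 3.0 | 287.8 |
| north run | 4.0 | 287.9 |
| north run | 5.0 | 287.1 |
| north run | 6.0 | 287.5 |
| north run | 7.0 | 287.9 |
| north run | 8.0 | 287.9 |

(standard deviation of a reading: 0.8 mM)

- Overall: substrate + partner -> product.
- Constant volume, constant temperature.
- An order is taken over about fifteen percent of the charge, up and down.

- order of the initial rate in [partner], near the charge of the east run, the rate being that where two percent of its substrate are product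
- order of the initial rate in [substrate], near the charge of the east run, the rate being that where two percent of its substrate are product (one fixed amount of product, the same in the runs compared)
- product in the south run at 8.0 min, as a share of the substrate charged

So I treated the south run as a question of selectivity: how the partner divides between product and loss. I counted partner not found in product, per product, at the last reading. This came to 0.303 in the north run and 0.931 in the east run. I assumed that the loss runs one order higher in [partner] than the product path, and that the product path is first order in [substrate]. This count should then follow the ratio of mean [partner] to mean [substrate], each mean taken halfway between start and end, if partner ended near zero, which I assumed too. In the north run that ratio was 0.309, and the count divided by it gave 0.978, the waste figure.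

For the south run I began by granting it the north run's share of partner, which gave 576 mM. The waste figure turned that into 418 mM. Putting each answer back gave 447 mM, then 442 mM.

The weak link was taking the figure from the north run by itself. The east run gave 1.23 for the ratio and 0.759 for the figure, and the south run's ratio of 0.709 lay between the two. I therefore used their mean, 0.869. Two more rounds gave 464 mM and 460 mM, or 61.4% of the substrate.

The forecast said 66%, within 57% to 77%, with orders of 1 in [partner] and 1.7 in [substrate]. It stood on another reading, that “the reaction seems to stop because activity dies”, and its share was higher than mine.

    substrate ⇌ intermediate (0.3576 /min, 0.1140 /min)
    intermediate + partner → product (5.346 /M/min)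
    substrate + partner + product → 2 product (34.92 /M²/min)
    2 partner → lost reagent (0.9540 /M/min)

The south run gave 69.0% at 8.0 min, inside the forecast's range and above my figure. The orders of the initial rate near the east run's charge came to 0.56 in [partner] and 0.78 in [substrate], each lower than the low end of the forecast's range. The step in which product joins substrate and partner moves the readings by 96 times the scatter, root mean square. Put through the south run, the 518 mM of product leaves 232 mM of partner not found in product, or 0.449 per product, against a ratio of 0.763. The south run's waste figure is therefore 0.588, below the north run's 0.978 and the east run's 0.759.

The data come from a simulation for substances that don't exist; scatter was added.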